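Numbering: O1, C2 (bears ring A, the phenol with the side chain), C3, C4, C5 (bears ring B, 4-hydroxyphenyl); ring C is the phenol at the end of the side chain. C3 and C4 are adjacent CH(CH3) carbons, each next to a benzylic ether carbon (C2, C5). The C3–C4 bond with its two methyls therefore maps onto the inner and terminal carbons of two ethynyl groups on one dibenzylic ether.
Retrosynthetic cuts, in order: the three O–Si bonds; the hydrogens added at C3, C4 and their methyls (back to a 3,4-dimethylene ring); C3–C4 (back to a 1,6-diyne ether); C2–O1 (ring-A propargylic carbonate plus ring-B propargylic alcohol); the C2–ethynyl and C5–ethynyl bonds; the ring A–side chain bond.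
Forward: the ring-B alcohol (3 steps) and the ring-A/ring-C carbonate (8 steps) are joined at C2–O1. The only new ring, the tetrahydrofuran, closes in step 13. The diene is then saturated and the phenols are freed.
Stereochemistry: the side-chain R centre comes from Ir–PHOX hydrogenation of a single E-alkene (step 9) and C5 from a lipase resolution (step 3). C2 comes from the Cu–pybox enantioconvergent etherification (step 12), and C3 and C4 from diimide addition to the face opposite the two cis aryl groups (step 14).

Key step: step 13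

Abbreviations: TBS = tert-butyldimethylsilyl, TBSO = tert-butyldimethylsilyloxy, pin = pinacolato, NBSH = 2-nitrobenzenesulfonohydrazide.
Assumption: the sense of induction in the two ligand-controlled steps (9 and 12) is taken from the parent phenyl substrates, (E)-1,2-diphenylpropene and 1-phenylprop-2-ynyl esters; both ligands are sold in either hand, so a reversed sense would be corrected by the mirror-image ligand alone.

Step 1
Reactants: 1 4-hydroxybenzaldehyde
Product: 2 4-(TBSO)benzaldehyde
Conditions: TBSCl, imidazole, DMF, 0 °C to rt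
Reagents that add atoms: tert-butyldimethylsilyl chloride (TBSCl), CC(C)(C)[Si](C)(C)Cl
Why: Imidazole-promoted O-silylation of a phenol is routine, and the aldehyde is not affected.

Step 2
Reactants: 2 4-(TBSO)benzaldehyde; 3 ethynylmagnesium bromide (0.5 M in THF)
Product: 4 rac-1-[4-(TBSO)phenyl]prop-2-yn-1-ol
Conditions: THF, 0 °C; aq. NH4Cl
Reagents that add atoms: none
Why: Grignard 1,2-addition of an alkynyl nucleophile to an aromatic aldehyde should give the racemic propargylic alcohol cleanly, the aryl silyl ether being stable to the reagent at 0 °C.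

Step 3
Reactants: 4 rac-1-[4-(TBSO)phenyl]prop-2-yn-1-ol
Product: 5 (S)-1-[4-(TBSO)phenyl]prop-2-yn-1-ol
Conditions: Novozym 435 (immobilised Candida antarctica lipase B), vinyl acetate, MTBE, 35 °C, stopped just past half conversion; silica gel
Reagents that add atoms: none
Why: Lipase-catalysed kinetic resolution by irreversible transesterification: with aryl as the large and ethynyl as the medium substituent the enzyme should acetylate the R alcohol, so that the S alcohol, whose carbinol carbon becomes C5, is left in high enantiomeric purity once conversion has passed one half and is separated from the acetate on silica.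

Step 4
Reactants: 6 4-iodophenol
Product: 7 tert-butyl(4-iodophenoxy)dimethylsilane
Conditions: TBSCl, imidazole, DMF, rt
Reagents that add atoms: tert-butyldimethylsilyl chloride (TBSCl), CC(C)(C)[Si](C)(C)Cl
Why: Imidazole-promoted O-silylation of a phenol, with the aryl iodide as a spectator.

Step 5
Reactants: 7 tert-butyl(4-iodophenoxy)dimethylsilane; 8 propyne (solution in THF)
Product: 9 tert-butyldimethyl[4-(prop-1-yn-1-yl)phenoxy]silane
Conditions: PdCl2(PPh3)2 (cat.), CuI (cat.), Et3N, THF, rt
Reagents that add atoms: none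
Why: Sonogashira coupling of an aryl iodide proceeds at room temperature, and the amine base spares the aryl silyl ether.

Step 6
Reactants: 9 tert-butyldimethyl[4-(prop-1-yn-1-yl)phenoxy]silane
Product: 10 (Z)-2-{1-[4-(TBSO)phenyl]prop-1-en-2-yl}-4,4,5,5-tetramethyl-1,3,2-dioxaborolane (aryl and methyl cis)
Conditions: B2pin2, CuCl, NaOtBu and P(p-tolyl)3 (each cat.), MeOH (2 equiv), THF, rt
Reagents that add atoms: bis(pinacolato)diboron, CC1(C)OB(OC1(C)C)B1OC(C)(C)C(C)(C)O1
Why: Copper-catalysed formal hydroboration (syn borylcupration, then protonation of the C–Cu bond by methanol): copper takes the benzylic carbon and boron the methyl-bearing carbon, which should give one regio- and stereoisomer with aryl and methyl cis.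

Step 7
Reactants: 11 4-bromo-2-iodophenol
Product: 12 (4-bromo-2-iodophenoxy)(tert-butyl)dimethylsilane
Conditions: TBSCl, imidazole, DMF, rt
Reagents that add atoms: tert-butyldimethylsilyl chloride (TBSCl), CC(C)(C)[Si](C)(C)Cl
Why: Imidazole-promoted O-silylation of a phenol, with both halides left in place.

Step 8
Reactants: 12 (4-bromo-2-iodophenoxy)(tert-butyl)dimethylsilane; 10 the (Z)-alkenyl boronate
Product: 13 (E)-2-[5-bromo-2-(TBSO)phenyl]-1-[4-(TBSO)phenyl]prop-1-ene (the two aryl groups trans)
Conditions: PdCl2(dppf) (cat.), aq. K3PO4, THF, 45 °C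
Reagents that add atoms: none
Why: Suzuki–Miyaura coupling with retention of alkene geometry; oxidative addition at the carbon–iodine bond is far faster than at carbon–bromine with this catalyst at mild temperature, so the bromide is kept for step 10.

Step 9
Reactants: 13 the (E)-alkene
Product: 14 (R)-2-[5-bromo-2-(TBSO)phenyl]-1-[4-(TBSO)phenyl]propane
Conditions: [Ir(cod)(L)]BArF (1 mol %; L = (S)-4-tert-butyl-2-[2-(di-o-tolylphosphanyl)phenyl]-4,5-dihydrooxazole, BArF = B[3,5-(CF3)2C6H3]4), H2 (50 bar), CH2Cl2, rt
Reagents that add atoms: none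
Why: Iridium-catalysed asymmetric hydrogenation of an unfunctionalised trisubstituted alkene: 13 belongs to the (E)-α-methylstilbene class on which Ir–PHOX catalysts perform best, the single alkene geometry from steps 6 and 8 lets the ligand deliver H2 to one face and set the R benzylic centre, and aryl bromide and aryl silyl ethers are inert to this catalyst.

Step 10
Reactants: 14 the (R)-aryl bromide
Product: 16 4-TBSO-3-{(2R)-1-[4-(TBSO)phenyl]propan-2-yl}benzaldehyde, via aryllithium 15 (not isolated)
Conditions: n-BuLi, THF, −78 °C; DMF, −78 °C to 0 °C; aq. NH4Cl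
Reagents that add atoms: N,N-dimethylformamide, CN(C)C=O
Why: Bromine–lithium exchange followed by formylation with DMF (Bouveault aldehyde synthesis); lithium sits para to the silyloxy group, so no O-to-C silyl shift can occur, and the tertiary benzylic centre is not touched at −78 °C.

Step 11
Reactants: 16 the ring-A aldehyde; 3 ethynylmagnesium bromide
Product: 18 tert-butyl 1-(4-TBSO-3-{(2R)-1-[4-(TBSO)phenyl]propan-2-yl}phenyl)prop-2-yn-1-yl carbonate (both carbinol epimers), via bromomagnesium alkoxide 17 (not isolated)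
Conditions: THF, 0 °C; then Boc2O, 0 °C to rt; water
Reagents that add atoms: di-tert-butyl dicarbonate (Boc2O), CC(C)(C)OC(=O)OC(=O)OC(C)(C)C
Why: Grignard 1,2-addition followed by O-acylation of the magnesium alkoxide with Boc2O in the same flask; the carbinol centre forms without control, which is harmless because the next step erases and resets it.

Step 12
Reactants: 18 the ring-A propargylic carbonate; 5 (S)-1-[4-(TBSO)phenyl]prop-2-yn-1-ol (3 equiv, excess recovered)
Product: 19 (R)-1-(4-TBSO-3-{(2R)-1-[4-(TBSO)phenyl]propan-2-yl}phenyl)prop-2-yn-1-yl (S)-1-[4-(TBSO)phenyl]prop-2-yn-1-yl ether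
Conditions: CuOTf·0.5C6H6 (10 mol %), 2,6-bis[(4S)-4-phenyl-4,5-dihydrooxazol-2-yl]pyridine ((S,S)-Ph-pybox, 12 mol %), iPr2NEt (20 mol %), 4 Å molecular sieves, CH2Cl2, −20 to 0 °C; minor diastereomer removed on silica
Reagents that add atoms: none
Why: Copper-catalysed asymmetric propargylic substitution with an alcohol as nucleophile: both epimers of 18 pass, via the copper acetylide and loss of CO2 and tert-butoxide, into one planar copper allenylidene, the pybox ligand steers the oxygen of 5 to one face of its γ-carbon and so sets C2 as R under catalyst control, while C5 is retained because its C–O bond is never broken.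

Step 13
Reactants: 19 the bis-propargylic ether
Product: 20 (2S,5R)-2-(4-TBSO-3-{(2R)-1-[4-(TBSO)phenyl]propan-2-yl}phenyl)-5-[4-(TBSO)phenyl]-3,4-dimethylenetetrahydrofuran (2,5-cis, C2 and C5 arranged in space as in the target)
Conditions: Pd2(dba)3·CHCl3 (2.5 mol %), P(o-tolyl)3 (10 mol %), AcOH (1.1 equiv), Et3SiH (3 equiv), toluene, rt; used at once
Reagents that add atoms: none
Why: Zerovalent palladium is protonated by acetic acid to H–Pd–OAc, which adds across one terminal alkyne with palladium on the inner carbon; this alkenylpalladium inserts the second alkyne inner carbon to inner carbon, forming C3–C4, and Et3SiH then replaces acetate by hydride so that reductive elimination releases the diene and zerovalent palladium. The closest known reaction type is the palladium-catalysed, acid- and silane-mediated reductive cyclisation of 1,6-diynes to 1,2-dialkylidene five-membered rings, a class that includes dipropargyl ethers. The one ring formed, O1–C2–C3–C4–C5, closes in the 5-exo-dig mode. No stereocentre is created: the C2–O1, C5–O1 and benzylic C–H bonds are spectators, so the R,S pair of 19 reappears as the 2,5-cis relationship of 20 (the descriptors read 2S,5R only because sp2 C3 and C4 now outrank the aryl groups). Cyclisation must outrun plain reduction or hydrosilylation of the alkynes, which the 1,6-spacing and the angle compression by the two aryl-bearing carbons secure, and either alkyne may react first since both orders converge on 20. The exocyclic double bonds must not drift into the ring towards the furan, which would erase C2 and C5; this is countered by room temperature, barely more than one equivalent of the weak acid, the bulky phosphine, a short reaction time and immediate use of the product.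

Step 14
Reactants: 20 the 3,4-dimethylene compound
Product: 23 all-cis (2R,3S,4R,5S)-3,4-dimethyl-2-(4-TBSO-3-{(2R)-1-[4-(TBSO)phenyl]propan-2-yl}phenyl)-5-[4-(TBSO)phenyl]tetrahydrofuran, via 3-methyl-4-methylene monoene 21 (not isolated), via 4-methyl-3-methylene monoene 22 (not isolated)
Conditions: NBSH (excess, in portions), Et3N, CH2Cl2, rt
Reagents that add atoms: none
Why: Diimide reduction, a concerted syn transfer of two hydrogens with no metal hydride to isomerise the diene or cleave the benzylic C–O bonds: allylic 1,3-strain against the exocyclic methylenes turns both cis aryl groups roughly perpendicular to the ring so that they cover one face, hydrogen reaches C3 and C4 from the other face, and both new methyl groups end up cis to the aryl groups (3S,4R).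

Step 15
Reactants: 23 the tris-TBS ether
Product: 24 (2R,3S,4R,5S)-2-{4-hydroxy-3-[(2R)-1-(4-hydroxyphenyl)propan-2-yl]phenyl}-5-(4-hydroxyphenyl)-3,4-dimethyltetrahydrofuran (CNP0232576.2)
Conditions: Bu4NF/AcOH (1:1, slight excess per silyl group), THF, 0 °C
Reagents that add atoms: none
Why: Fluoride-induced cleavage of aryl silyl ethers; buffering with acetic acid keeps the liberated phenols protonated, which suppresses para-quinone-methide ring opening and hence epimerisation at C2 and C5 of the strained all-cis ring.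

Compound list
1 | 4-hydroxybenzaldehyde | O=Cc1ccc(O)cc1 | starting material
2 | 4-(TBSO)benzaldehyde | O=Cc1ccc(O[Si](C)(C)C(C)(C)C)cc1 | intermediate
3 | ethynylmagnesium bromide | C#C[Mg]Br | starting material
4 | rac-1-[4-(TBSO)phenyl]prop-2-yn-1-ol | C#CC(O)c1ccc(O[Si](C)(C)C(C)(C)C)cc1 | intermediate
5 | (S)-1-[4-(TBSO)phenyl]prop-2-yn-1-ol | O[C@@H](C#C)c1ccc(O[Si](C)(C)C(C)(C)C)cc1 | intermediate
6 | 4-iodophenol | Oc1ccc(I)cc1 | starting material
7 | tert-butyl(4-iodophenoxy)dimethylsilane | CC(C)(C)[Si](C)(C)Oc1ccc(I)cc1 | intermediate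
8 | propyne | CC#C | starting material
9 | tert-butyldimethyl[4-(prop-1-yn-1-yl)phenoxy]silane | CC#Cc1ccc(O[Si](C)(C)C(C)(C)C)cc1 | intermediate
10 | (Z)-2-{1-[4-(TBSO)phenyl]prop-1-en-2-yl}-4,4,5,5-tetramethyl-1,3,2-dioxaborolane | C/C(B1OC(C)(C)C(C)(C)O1)=C\c1ccc(O[Si](C)(C)C(C)(C)C)cc1 | intermediate
11 | 4-bromo-2-iodophenol | Oc1ccc(Br)cc1I | starting material
12 | (4-bromo-2-iodophenoxy)(tert-butyl)dimethylsilane | CC(C)(C)[Si](C)(C)Oc1ccc(Br)cc1I | intermediate
13 | (E)-2-[5-bromo-2-(TBSO)phenyl]-1-[4-(TBSO)phenyl]prop-1-ene | C/C(c1cc(Br)ccc1O[Si](C)(C)C(C)(C)C)=C\c1ccc(O[Si](C)(C)C(C)(C)C)cc1 | intermediate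
14 | (R)-2-[5-bromo-2-(TBSO)phenyl]-1-[4-(TBSO)phenyl]propane | Brc1ccc(O[Si](C)(C)C(C)(C)C)c([C@H](C)Cc2ccc(O[Si](C)(C)C(C)(C)C)cc2)c1 | intermediate
15 | aryllithium from 14 (not isolated) | [Li]c1ccc(O[Si](C)(C)C(C)(C)C)c([C@H](C)Cc2ccc(O[Si](C)(C)C(C)(C)C)cc2)c1 | intermediate
16 | 4-TBSO-3-{(2R)-1-[4-(TBSO)phenyl]propan-2-yl}benzaldehyde | O=Cc1ccc(O[Si](C)(C)C(C)(C)C)c([C@H](C)Cc2ccc(O[Si](C)(C)C(C)(C)C)cc2)c1 | intermediate
17 | bromomagnesium alkoxide of the ring-A propargylic alcohol, both carbinol epimers (not isolated) | C#CC(O[Mg]Br)c1ccc(O[Si](C)(C)C(C)(C)C)c([C@H](C)Cc2ccc(O[Si](C)(C)C(C)(C)C)cc2)c1 | intermediate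
18 | tert-butyl 1-(4-TBSO-3-{(2R)-1-[4-(TBSO)phenyl]propan-2-yl}phenyl)prop-2-yn-1-yl carbonate, both carbinol epimers | C#CC(OC(=O)OC(C)(C)C)c1ccc(O[Si](C)(C)C(C)(C)C)c([C@H](C)Cc2ccc(O[Si](C)(C)C(C)(C)C)cc2)c1 | intermediate
19 | bis-propargylic ether, ring-A carbinol R, ring-B carbinol S, side chain R | C#C[C@H](c1ccc(O[Si](C)(C)C(C)(C)C)c([C@H](C)Cc2ccc(O[Si](C)(C)C(C)(C)C)cc2)c1)O[C@@H](C#C)c1ccc(O[Si](C)(C)C(C)(C)C)cc1 | intermediate
20 | (2S,5R)-2,5-cis-diaryl-3,4-dimethylenetetrahydrofuran, tris-TBS ether | C=C1C(=C)[C@H](c2ccc(O[Si](C)(C)C(C)(C)C)c([C@H](C)Cc3ccc(O[Si](C)(C)C(C)(C)C)cc3)c2)O[C@@H]1c1ccc(O[Si](C)(C)C(C)(C)C)cc1 | intermediate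
21 | (2R,3S,5S)-3-methyl-4-methylene monoene, tris-TBS ether (not isolated) | C=C1[C@H](C)[C@H](c2ccc(O[Si](C)(C)C(C)(C)C)c([C@H](C)Cc3ccc(O[Si](C)(C)C(C)(C)C)cc3)c2)O[C@@H]1c1ccc(O[Si](C)(C)C(C)(C)C)cc1 | intermediate
22 | (2R,4R,5S)-4-methyl-3-methylene monoene, tris-TBS ether (not isolated) | C[C@@H]1C(=C)[C@H](c2ccc(O[Si](C)(C)C(C)(C)C)c([C@H](C)Cc3ccc(O[Si](C)(C)C(C)(C)C)cc3)c2)O[C@@H]1c1ccc(O[Si](C)(C)C(C)(C)C)cc1 | intermediate
23 | all-cis (2R,3S,4R,5S)-2,5-diaryl-3,4-dimethyltetrahydrofuran, tris-TBS ether | C[C@@H]1[C@H](C)[C@H](c2ccc(O[Si](C)(C)C(C)(C)C)c([C@H](C)Cc3ccc(O[Si](C)(C)C(C)(C)C)cc3)c2)O[C@@H]1c1ccc(O[Si](C)(C)C(C)(C)C)cc1 | intermediate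
24 | CNP0232576.2, (2R,3S,4R,5S)-2-{4-hydroxy-3-[(2R)-1-(4-hydroxyphenyl)propan-2-yl]phenyl}-5-(4-hydroxyphenyl)-3,4-dimethyltetrahydrofuran | C[C@@H]1[C@H](C)[C@H](c2ccc(O)c([C@H](C)Cc3ccc(O)cc3)c2)O[C@@H]1c1ccc(O)cc1 | target

Total step count: 15.
Longest linear sequence: 11 steps from 4-iodophenol (steps 4, 5, 6, 8, 9, 10, 11, 12, 13, 14, 15).

Steps most likely to fail

**Step 12.** Capture of the copper allenylidene by a hindered secondary alcohol may be slow. Carbon attack by copper acetylides and oligomerisation could then compete, and a mismatch between the ligand and the chiral nucleophile could erode facial control.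
The fallback is a Nicholas reaction that sets out from 18 (with 5) and returns at 19.
- Treatment of 18 with Co2(CO)8 in CH2Cl2 should give the hexacarbonyldicobalt complex of the carbonate F1.
- BF3·OEt2 at −78 °C, with 5 and 2,6-di-tert-butyl-4-methylpyridine present, ionises only the cobalt-bearing partner. This should give the cobalt-complexed ether of 2S configuration F2 together with its 2R epimer F3, and the two are separated on silica.
- Me3NO in CH2Cl2 removes the metal from F2 and delivers 19.
- Control at C2 is given up for a more dependable C–O bond formation. C5 and the side chain still fix the absolute series, so separating the diastereomers leaves a single enantiomer.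

**Step 13.** The exocyclic double bonds may migrate into the ring under palladium hydride or acid, with loss of C2 and C5. The silane may reduce or hydrosilylate the alkynes before ring closure. The s-cis diene may undergo self-Diels–Alder addition on concentration.
The fallback sets out from 19 and returns at 20, and it forms the same C3–C4 bond stepwise.
- Molybdenum-catalysed hydrostannation selective for the inner alkyne carbon (Bu3SnH, Mo(CO)3(CNtBu)3 cat., THF, 55 °C) places tin on the inner carbon of both propargylic-ether alkynes. This should give the bis(1-aryl-2-tributylstannylprop-2-enyl) ether F4.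
- Excess CuCl in DMF at rt then couples the two alkenyl–tin carbons intramolecularly by oxidative homocoupling. The ring closes to 20 without acid, hydride or palladium.

**Step 14.** The very small reagent may discriminate poorly between the two faces, or the reduction may stall after the first hydrogen transfer at the crowded second methylene.
The fallback sets out from 20 and returns at 23. A bulky borane chooses the face, and the oxygen introduced is removed afterwards.
- 9-BBN-H (2.5 equiv, THF, rt) should add from the open face to give the 3,4-bis[(9-borabicyclo[3.3.1]nonan-9-yl)methyl] adduct F5, which is not isolated.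
- NaBO3·4H2O oxidises it to the all-cis 3,4-bis(hydroxymethyl) compound F6.
- MsCl and Et3N at −20 °C give the bis(methanesulfonate) F7.
- LiBHEt3 in THF displaces both sulfonates by hydride and gives 23.

Further compounds
F1 | step 12 | hexacarbonyldicobalt complex of carbonate 18 (both carbinol epimers) | [CH]12[Co]3(=C=O)(=C=O)(=C=O)[Co]1(=C=O)(=C=O)(=C=O)C23C(OC(=O)OC(C)(C)C)c1ccc(O[Si](C)(C)C(C)(C)C)c([C@H](C)Cc2ccc(O[Si](C)(C)C(C)(C)C)cc2)c1
F2 | step 12 | hexacarbonyldicobalt complex (ring-A alkyne) of ether 19, 2S | [CH]12[Co]3(=C=O)(=C=O)(=C=O)[Co]1(=C=O)(=C=O)(=C=O)C23[C@H](c1ccc(O[Si](C)(C)C(C)(C)C)c([C@H](C)Cc2ccc(O[Si](C)(C)C(C)(C)C)cc2)c1)O[C@@H](C#C)c1ccc(O[Si](C)(C)C(C)(C)C)cc1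
F3 | step 12 | 2R epimer of F2 | [CH]12[Co]3(=C=O)(=C=O)(=C=O)[Co]1(=C=O)(=C=O)(=C=O)C23[C@@H](c1ccc(O[Si](C)(C)C(C)(C)C)c([C@H](C)Cc2ccc(O[Si](C)(C)C(C)(C)C)cc2)c1)O[C@@H](C#C)c1ccc(O[Si](C)(C)C(C)(C)C)cc1
F4 | step 13 | bis(1-aryl-2-tributylstannylprop-2-enyl) ether, C2 and C5 as in 19 | C=C([Sn](CCCC)(CCCC)CCCC)[C@H](c1ccc(O[Si](C)(C)C(C)(C)C)c([C@H](C)Cc2ccc(O[Si](C)(C)C(C)(C)C)cc2)c1)O[C@@H](C(=C)[Sn](CCCC)(CCCC)CCCC)c1ccc(O[Si](C)(C)C(C)(C)C)cc1
F5 | step 14 | all-cis 3,4-bis[(9-borabicyclo[3.3.1]nonan-9-yl)methyl] adduct, tris-TBS ether | C1CC2CCCC(C1)B2C[C@@H]3[C@H](CB4C5CCCC4CCC5)[C@H](c4ccc(O[Si](C)(C)C(C)(C)C)c([C@H](C)Cc5ccc(O[Si](C)(C)C(C)(C)C)cc5)c4)O[C@@H]3c1ccc(O[Si](C)(C)C(C)(C)C)cc1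
F6 | step 14 | all-cis 3,4-bis(hydroxymethyl) compound, tris-TBS ether | OC[C@@H]1[C@H](CO)[C@H](c2ccc(O[Si](C)(C)C(C)(C)C)c([C@H](C)Cc3ccc(O[Si](C)(C)C(C)(C)C)cc3)c2)O[C@@H]1c1ccc(O[Si](C)(C)C(C)(C)C)cc1
F7 | step 14 | all-cis 3,4-bis(methanesulfonyloxymethyl) compound, tris-TBS ether | CS(=O)(=O)OC[C@@H]1[C@H](COS(C)(=O)=O)[C@H](c2ccc(O[Si](C)(C)C(C)(C)C)c([C@H](C)Cc3ccc(O[Si](C)(C)C(C)(C)C)cc3)c2)O[C@@H]1c1ccc(O[Si](C)(C)C(C)(C)C)cc1
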